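## Analysis of the target

- The target is a germacranolide. The carbocycle is a ten-membered ring (C1–C10) with a Z C1=C10 alkene (methyl C14 on C10) and an E C4=C5 alkene (methyl C15 on C4). It is cis-fused across C6–C7 to an α-methylene-γ-butyrolactone (O–C6, C7, C11=C13, C12=O).
- C6 to C9 are four contiguous stereocentres, (6S,7R,8S,9R). They carry the lactone oxygen, a tertiary hydroxyl at the ring fusion, the angelate and a secondary hydroxyl.
- O7 and O8 lie on one face of the ring; O6 and O9 lie on the other. The O8/O9 pair is threo, as in the two carbinol carbons of D-tartaric acid.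
- Sensitive groups: the exo-methylene lactone (Michael acceptor), the Z-angelate (isomerises to the tiglate), the medium-ring 1,5-diene (transannular reactions under acid), and the O8/O9 pair (acyl migration, translactonisation to the 8,12-olide).
- The hard points are the strained ring with three geometrically defined alkenes, the fully substituted oxygenated C7, and acylating O8 alone among three hydroxyls.
- The strategy rests on the C6–O/C7–O pair: the two oxygens are trans to each other and O7 is syn to O8. This is the pattern left by epoxidation of a ring-cis C6=C7 alkene from the face of the C8 hydroxyl, followed by backside opening at C6 by the C12 carboxyl. C6, C7 and the lactone ring can therefore all be derived from the C8 carbinol.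

## Retrosynthetic reasoning

**30 ⇐ 29 ⇐ 27 + 28.** The last bonds cut are O9–Si and the O8–acyl bond. The angelate comes in as late as possible because it isomerises easily. Lactone 27 offers exactly one acylable hydroxyl: O7 is tertiary and O9 is silylated. The forward steps must acylate without Z/E leakage and desilylate without touching the methylene lactone.

**27 ⇐ 25 (through 26).** C6–O and C7–O are cut together. This removes the lactone ring and both new stereocentres and leaves a ring-cis C6=C7 alkene flanked by the C8 carbinol and by the C12 acid on C11. Cutting here, and not at C7–C11 or C6–C7, turns the oxygenated quaternary C7 into a consequence of the C8 centre. The forward reaction has to epoxidise one alkene of four on one face and open the epoxide at C6 with inversion.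

**25 ⇐ 24 ⇐ 23.** The acid and the C8 hydroxyl stay masked (methyl ester, TES ether) until just before use, because together they can close to the 8,12-olide. The TES/TBS pair lets O8 be freed while O9 stays covered.

**23 ⇐ 21 + 22.** C7–C11 is cut to a ring alkenylstannane and the three-carbon bromoacrylate 22. The acrylate is attached only after ring closure: a 2-dienyl acrylate would not survive the sulfonyl carbanion or the hydride used on the way to 21. The forward reaction is a Stille coupling with retention at C7.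

**21 ⇐ 20 ⇐ 19.** The ring is opened at C2–C3, the only ring bond flanked by two allylic carbons and remote from every stereocentre. C3 becomes a sulfone-stabilised carbanion and C2 an allylic bromide. The sulfone sits on C3 so that it arrives with the small fragment 4; it is removed reductively after cyclisation.

**19 ⇐ 18 ⇐ 17 ⇐ 16 ⇐ 15 + 4.** The C7–Sn and C6–H bonds go back to a C6≡C7 alkyne; syn hydrostannation fixes C5 cis to C8. The C5–C6 bond goes back to a Sonogashira coupling of alkyne 15 with E-iodide 4, whose geometry becomes the E C4=C5 alkene.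

**15 ⇐ 14 ⇐ 13 ⇐ 12 ⇐ 10 ⇐ 9 ⇐ 8 ⇐ 7 ⇐ 6 ⇐ 5.** C8 and C9 with their oxygens are the carbinol carbons of 5; C10 and C7 are its carboxyl carbons. C6 is added by one-carbon homologation of the C7 aldehyde. C1, C2 and C14 are added at C10 by dibromo-olefination, carboxylation and methyl cuprate addition; the syn cuprate addition gives the Z alkene. Mono-silylation of the symmetric diol (6) and reduction of only the ester next to the free hydroxyl (7) distinguish the two ends and the two hydroxyls in two steps.

**4 ⇐ 3 ⇐ 2 ⇐ 1.** The C3–C5/C15 unit comes from 1 by syn carbometalation, which sets the E geometry, followed by exchange of the hydroxyl for the sulfone.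

## Alternatives that were turned down

**Alternative 1:** The ring is cut at C1–C2.
- Forward key step: a terminal C2=C3 alkene is hydroborated with 9-BBN, and the primary alkylborane is coupled under PdCl2(dppf) catalysis with a Z vinyl iodide at C1. The product is the protected cyclodecadiene A1, in which C6–C9 already carry their four oxygens (from a hexose) and C7 carries a silyl-capped ethynyl group as the seed of the lactone.
- For it: an sp3–sp2 Suzuki closure is one of the most dependable ways to make a medium ring, it retains the alkene geometry, and it avoids a strained conjugated triene and tin.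
- Against it: the hexose has to be trimmed and extended at both ends under orthogonal protection of four oxygens. The tertiary C7 carbinol needs a face-selective addition to a ketone. After A1 the alkyne must still be turned into the C11–C13 acrylate, lactonised onto O6, and O7/O8/O9 must be freed and told apart.
- Comparison: on the ring closure itself this alternative is stronger than the sulfone alkylation and desulfonylation used here. In its place the chosen route takes only two stereocentres from the chiral pool, makes C6, C7 and the lactone in one late step from C8, and leaves O8 as the only free secondary hydroxyl.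

**Alternative 2:** C5–C6 and C4–C15 are cut at once.
- Forward key step: Ni(cod)2 with an N-heterocyclic carbene joins a C6 aldehyde to the terminal carbon of a C4≡C5 alkyne through an oxanickelacycle, and MeZnCl delivers C15 to C4. The product is the ten-membered allylic alcohol A2, with O6 free and the C11 unit present as a protected 2-propenyl alcohol.
- For it: ring, E trisubstituted alkene and C15 are made in one operation, and O6 appears directly where the lactone needs it. On convergence at this stage it is stronger than the chosen route.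
- Against it: C6 becomes a stereocentre during the macrocyclisation, under the control of only the neighbouring quaternary C7 and the ring conformation. The site of C–C bond formation on a terminal alkyne in a ten-membered closure depends on ligand and ring size. The aldehyde sits next to a fully substituted carbon. Oxidation of C12, lactonisation and O8/O9 differentiation still follow.
- Comparison: the chosen key step derives C6 by stereospecific inversion of an epoxide whose face is fixed by O8, which is firmer control than a macrocyclic carbonyl addition.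

**Alternative 3:** No ring bond of the target is cut; the C5–C10 bond of a cis-fused decalin is.
- Forward key step: an alkoxide adds to a C4 pinacol boronate, and the ate complex fragments with loss of a C1 mesylate. This forms both ring alkenes and opens the decalin to the cyclodecadiene A3.
- For it: the fragmentation is stereospecific, so both alkene geometries follow from the decalin configuration, and no entropically costly cyclisation is needed. On alkene geometry it is stronger than the chosen route, which relies on three separate addition reactions.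
- Against it: the decalin must carry the C6–C9 oxygens, the C7 alkynyl carbinol, the leaving group and the boron in one defined relative configuration. That is more stereocentres than the target has. β-Oxygenated fragmentation substrates can also eliminate. The lactone work after A3 is the same as in Alternative 1.
- Comparison: the chosen route is much shorter and carries no stereocentre that is later destroyed.

Key step: step 22

Assumption (chemistry): hydroxy acid 25 is taken to survive brief handling at or below room temperature without closing onto O8; it is made and used without storage.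

Abbreviations: TBS = tert-butyldimethylsilyl, TES = triethylsilyl. Atom labels C1–C15 are those of the target.

## Route

Step 1
Reactants: 1 prop-2-yn-1-ol
Product: 2 (2E)-3-iodo-2-methylprop-2-en-1-ol
Conditions: Me3Al (3 equiv), Cp2ZrCl2 (25 mol%), CH2Cl2, 0 °C to rt; then I2, THF, −30 to 0 °C
Reagents that add atoms: trimethylaluminium, C[Al](C)C; iodine, II
Why: Zirconium-catalysed carboalumination adds methyl and aluminium syn across the alkyne with methyl on the internal carbon; iodinolysis of the C–Al bond with retention should give the E iodide, which places C15 cis to the future C5–C6 bond.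

Step 2
Reactants: 2 (2E)-3-iodo-2-methylprop-2-en-1-ol
Product: 3 (1E)-3-bromo-1-iodo-2-methylprop-1-ene
Conditions: CBr4, PPh3, CH2Cl2, 0 °C
Reagents that add atoms: carbon tetrabromide, BrC(Br)(Br)Br
Why: Appel bromination of a primary allylic alcohol under neutral conditions; the vinyl iodide and the alkene geometry are not touched.

Step 3
Reactants: 3 (1E)-3-bromo-1-iodo-2-methylprop-1-ene
Product: 4 {[(2E)-3-iodo-2-methylprop-2-en-1-yl]sulfonyl}benzene
Conditions: PhSO2Na, DMF, rt
Reagents that add atoms: sodium benzenesulfinate, [Na+].[O-]S(=O)c1ccccc1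
Why: SN2 displacement of the primary allylic bromide by sulfinate sulfur; no stereocentre is involved and the E iodide is inert.

Step 4
Reactants: 5 diethyl (2S,3S)-2,3-dihydroxybutanedioate (diethyl D-tartrate)
Product: 6 diethyl (2S,3S)-2-(TBS-oxy)-3-hydroxybutanedioate
Conditions: TBSCl (1.0 equiv), imidazole, DMF, 0 °C
Reagents that add atoms: tert-butyldimethylsilyl chloride, CC(C)(C)[Si](C)(C)Cl
Why: The two hydroxyls of the C2-symmetric diol are equivalent, so any mono-silylation gives one compound, and the second silylation is slowed by the neighbouring silyl ether; the silylated oxygen becomes O9.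

Step 5
Reactants: 6 diethyl (2S,3S)-2-(TBS-oxy)-3-hydroxybutanedioate
Product: 7 ethyl (2S,3R)-2-(TBS-oxy)-3,4-dihydroxybutanoate
Conditions: BH3·SMe2 (1.1 equiv), NaBH4 (5 mol%), THF, 0 °C to rt; MeOH quench
Reagents that add atoms: none
Why: Hydroxyl-directed borane reduction: the borane bound to the free hydroxyl reduces only the ester α to it, so the C7 ester goes to the alcohol and the α-silyloxy C10 ester stays; crude 7 is silylated at once because it can close to a γ-lactone.

Step 6
Reactants: 7 ethyl (2S,3R)-2-(TBS-oxy)-3,4-dihydroxybutanoate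
Product: 8 ethyl (2S,3R)-2-(TBS-oxy)-3,4-bis(TES-oxy)butanoate
Conditions: Et3SiCl (2.5 equiv), imidazole, DMAP (cat.), CH2Cl2, 0 °C
Reagents that add atoms: chlorotriethylsilane, CC[Si](CC)(CC)Cl
Why: Routine silylation of a primary and a secondary hydroxyl; it puts the labile TES group on O8 and on the C7 oxygen.

Step 7
Reactants: 8 ethyl (2S,3R)-2-(TBS-oxy)-3,4-bis(TES-oxy)butanoate
Product: 9 (2S,3R)-2-(TBS-oxy)-3,4-bis(TES-oxy)butanal
Conditions: i-Bu2AlH (1.1 equiv), CH2Cl2, −78 °C
Reagents that add atoms: none
Why: Half-reduction of an α-silyloxy ester; the tetrahedral aluminate is stable at −78 °C and releases the C10 aldehyde on work-up without epimerising C9.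

Step 8
Reactants: 9 (2S,3R)-2-(TBS-oxy)-3,4-bis(TES-oxy)butanal
Product: 10 (3R,4R)-1,1-dibromo-3-(TBS-oxy)-4,5-bis(TES-oxy)pent-1-ene
Conditions: CBr4, PPh3, 2,6-lutidine, CH2Cl2, 0 °C
Reagents that add atoms: carbon tetrabromide, BrC(Br)(Br)Br
Why: Corey–Fuchs dibromo-olefination (Wittig reaction of the dibromomethylene ylide) adds C1; the buffered conditions keep the silyl ethers intact.

Step 9
Reactants: 10 (3R,4R)-1,1-dibromo-3-(TBS-oxy)-4,5-bis(TES-oxy)pent-1-ene
Product: 12 methyl (4R,5R)-4-(TBS-oxy)-5,6-bis(TES-oxy)hex-2-ynoate, via lithium acetylide 11 (not isolated)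
Conditions: n-BuLi (2.1 equiv), THF, −78 °C; then ClCO2Me, −78 to −20 °C
Reagents that add atoms: methyl chloroformate, COC(=O)Cl
Why: Second stage of the Corey–Fuchs sequence: elimination and bromine–lithium exchange give the acetylide, which is acylated in the same flask to add C2 as the ester carbon.

Step 10
Reactants: 12 methyl (4R,5R)-4-(TBS-oxy)-5,6-bis(TES-oxy)hex-2-ynoate
Product: 13 methyl (2Z,4R,5R)-4-(TBS-oxy)-3-methyl-5,6-bis(TES-oxy)hex-2-enoate
Conditions: Me2CuLi (from MeLi and CuI), THF, −78 °C; aq. NH4Cl at −78 °C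
Reagents that add atoms: lithium dimethylcuprate, [Li+].C[Cu-]C
Why: Conjugate carbocupration of an ynoate is a syn addition: methyl C14 goes to C10 and copper to C1. Protonation with retention at −78 °C, before the alkenylcopper can equilibrate, should leave the ester cis to C9, which is the Z C1=C10 geometry.

Step 11
Reactants: 13 methyl (2Z,4R,5R)-4-(TBS-oxy)-3-methyl-5,6-bis(TES-oxy)hex-2-enoate
Product: 14 methyl (2Z,4R,5S)-4-(TBS-oxy)-3-methyl-6-oxo-5-(TES-oxy)hex-2-enoate
Conditions: (COCl)2, DMSO, CH2Cl2, −78 to −40 °C; then Et3N, −78 to 0 °C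
Reagents that add atoms: none
Why: Under Swern conditions a primary TES ether is cleaved and oxidised directly to the aldehyde while secondary TES and TBS ethers survive; this frees C7 as the aldehyde without a separate deprotection.

Step 12
Reactants: 14 methyl (2Z,4R,5S)-4-(TBS-oxy)-3-methyl-6-oxo-5-(TES-oxy)hex-2-enoate
Product: 15 methyl (2Z,4R,5R)-4-(TBS-oxy)-3-methyl-5-(TES-oxy)hept-2-en-6-ynoate
Conditions: dimethyl (1-diazo-2-oxopropyl)phosphonate, K2CO3, MeOH, 0 °C to rt
Reagents that add atoms: dimethyl (1-diazo-2-oxopropyl)phosphonate, COP(=O)(OC)C(=[N+]=[N-])C(C)=O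
Why: Ohira–Bestmann (Seyferth–Gilbert) homologation adds C6 and gives the terminal alkyne under conditions mild enough for an α-silyloxy aldehyde and a methyl ester.

Step 13
Reactants: 15 methyl (2Z,4R,5R)-4-(TBS-oxy)-3-methyl-5-(TES-oxy)hept-2-en-6-ynoate; 4 {[(2E)-3-iodo-2-methylprop-2-en-1-yl]sulfonyl}benzene
Product: 16 methyl (2Z,4R,5R,8E)-10-(benzenesulfonyl)-4-(TBS-oxy)-3,9-dimethyl-5-(TES-oxy)deca-2,8-dien-6-ynoate
Conditions: Pd(PPh3)2Cl2 (5 mol%), CuI (10 mol%), Et3N, THF, rt, degassed
Reagents that add atoms: none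
Why: Sonogashira coupling forms C5–C6 with retention of the E iodide geometry, so C15 ends cis to C6.

Step 14
Reactants: 16 methyl (2Z,4R,5R,8E)-10-(benzenesulfonyl)-4-(TBS-oxy)-3,9-dimethyl-5-(TES-oxy)deca-2,8-dien-6-ynoate
Product: 17 (2Z,4R,5R,8E)-10-(benzenesulfonyl)-4-(TBS-oxy)-3,9-dimethyl-5-(TES-oxy)deca-2,8-dien-6-yn-1-ol
Conditions: i-Bu2AlH (2.5 equiv), CH2Cl2, −78 °C
Reagents that add atoms: none
Why: 1,2-Reduction of the enoate to the primary allylic alcohol (C2); doing it here removes the only conjugate acceptor before the tin hydride step.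

Step 15
Reactants: 17 (2Z,4R,5R,8E)-10-(benzenesulfonyl)-4-(TBS-oxy)-3,9-dimethyl-5-(TES-oxy)deca-2,8-dien-6-yn-1-ol
Product: 18 (2Z,4R,5S,6E,8E)-10-(benzenesulfonyl)-4-(TBS-oxy)-3,9-dimethyl-6-(tributylstannyl)-5-(TES-oxy)deca-2,6,8-trien-1-ol (tin on C7; C5 cis to C8)
Conditions: Bu3SnH (1.3 equiv, slow addition), Pd(PPh3)2Cl2 (5 mol%), THF, 0 °C to rt
Reagents that add atoms: tributyltin hydride, CCCC[SnH](CCCC)CCCC
Why: Palladium-catalysed hydrostannation is a syn addition, so H on C6 and Sn on C7 end cis and C5 ends cis to C8 (the ring-cis C6=C7 geometry). The inductive pull of the C8 oxygen polarises the alkyne so that hydride should go to the dienyl terminus C6 and tin to C7, as is usual for internal propargylic ethers carrying an sp2 group at the far end.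

Step 16
Reactants: 18 (2Z,4R,5S,6E,8E)-10-(benzenesulfonyl)-4-(TBS-oxy)-3,9-dimethyl-6-(tributylstannyl)-5-(TES-oxy)deca-2,6,8-trien-1-ol
Product: 19 (2Z,4R,5S,6E,8E)-10-(benzenesulfonyl)-1-bromo-4-(TBS-oxy)-3,9-dimethyl-6-(tributylstannyl)-5-(TES-oxy)deca-2,6,8-triene
Conditions: CBr4, PPh3, 2,6-lutidine, CH2Cl2, −20 °C
Reagents that add atoms: carbon tetrabromide, BrC(Br)(Br)Br
Why: Appel bromination of the primary allylic alcohol; the base scavenges HBr so that the alkenylstannane is not protodestannylated.

Step 17
Reactants: 19 (2Z,4R,5S,6E,8E)-10-(benzenesulfonyl)-1-bromo-4-(TBS-oxy)-3,9-dimethyl-6-(tributylstannyl)-5-(TES-oxy)deca-2,6,8-triene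
Product: 20 tributyl[(1E,3E,7Z,9R,10S)-5-(benzenesulfonyl)-9-(TBS-oxy)-4,8-dimethyl-10-(TES-oxy)cyclodeca-1,3,7-trien-1-yl]stannane (sulfone on C3, both epimers)
Conditions: LiN(SiMe3)2 (1.2 equiv), THF, −78 to −20 °C, 1 mM, syringe-pump addition of 19 to the base
Reagents that add atoms: none
Why: Intramolecular SN2 alkylation of the α-sulfonyl allylic carbanion (C3) by the primary allylic bromide (C2), the classical closure of germacrane-type rings. High dilution and inverse addition suppress oligomers, and the Z C1=C10 and ring-cis C6=C7 alkenes bring the ends together. O8 must be silylated here because a free alkoxide would close a six-membered ether onto C2.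

Step 18
Reactants: 20 tributyl[(1E,3E,7Z,9R,10S)-5-(benzenesulfonyl)-9-(TBS-oxy)-4,8-dimethyl-10-(TES-oxy)cyclodeca-1,3,7-trien-1-yl]stannane
Product: 21 tributyl[(1E,3E,7Z,9R,10S)-9-(TBS-oxy)-4,8-dimethyl-10-(TES-oxy)cyclodeca-1,3,7-trien-1-yl]stannane
Conditions: Pd(dppp)Cl2 (10 mol%), LiBHEt3 (3 equiv), THF, 0 °C
Reagents that add atoms: none
Why: Palladium-catalysed reductive desulfonylation: zerovalent palladium ionises the allylic C3–S bond to a π-allyl complex and hydride is delivered to the less substituted terminus C3. This keeps the C4=C5/C6=C7 diene conjugated and E at C4=C5; silyl ethers and the alkenylstannane tolerate the hydride, which is why the ester-bearing C11 unit is attached only afterwards.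

Step 19
Reactants: 21 tributyl[(1E,3E,7Z,9R,10S)-9-(TBS-oxy)-4,8-dimethyl-10-(TES-oxy)cyclodeca-1,3,7-trien-1-yl]stannane; 22 methyl 2-bromoprop-2-enoate
Product: 23 methyl 2-[(1Z,3E,7Z,9R,10R)-9-(TBS-oxy)-4,8-dimethyl-10-(TES-oxy)cyclodeca-1,3,7-trien-1-yl]prop-2-enoate
Conditions: Pd(PPh3)4 (10 mol%), Cu(O2C-2-thienyl) (CuTC, 1.5 equiv), DMF, 0 °C to rt
Reagents that add atoms: none
Why: Copper-assisted Stille coupling forms C7–C11 with retention at C7. The copper carboxylate takes up the tin and speeds transmetalation of the hindered α-branched alkenylstannane at room temperature, which spares the polymerisable bromoacrylate.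

Step 20
Reactants: 23 methyl 2-[(1Z,3E,7Z,9R,10R)-9-(TBS-oxy)-4,8-dimethyl-10-(TES-oxy)cyclodeca-1,3,7-trien-1-yl]prop-2-enoate
Product: 24 methyl 2-[(1Z,3E,7Z,9R,10R)-9-(TBS-oxy)-10-hydroxy-4,8-dimethylcyclodeca-1,3,7-trien-1-yl]prop-2-enoate
Conditions: PPTS, MeOH/CH2Cl2 (1:1), 0 °C
Reagents that add atoms: none
Why: Acid-catalysed methanolysis removes the more labile TES ether on O8 and leaves the hindered TBS ether on O9; any 8,12-lactone formed from 24 is reopened by the base of the next step.

Step 21
Reactants: 24 methyl 2-[(1Z,3E,7Z,9R,10R)-9-(TBS-oxy)-10-hydroxy-4,8-dimethylcyclodeca-1,3,7-trien-1-yl]prop-2-enoate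
Product: 25 2-[(1Z,3E,7Z,9R,10R)-9-(TBS-oxy)-10-hydroxy-4,8-dimethylcyclodeca-1,3,7-trien-1-yl]prop-2-enoic acid (germacrane numbering: 8R,9R)
Conditions: LiOH·H2O, THF/H2O (3:1), 0 °C to rt; then 0.5 M aq. H3PO4 to pH 5, 0 °C
Reagents that add atoms: lithium hydroxide, [Li+].[OH-]
Why: Saponification of the 2-substituted acrylate; under base the open hydroxy carboxylate is the stable form, and acidification only to pH 5 in the cold should deliver the hydroxy acid for immediate use.

Step 22
Reactants: 25 2-[(1Z,3E,7Z,9R,10R)-9-(TBS-oxy)-10-hydroxy-4,8-dimethylcyclodeca-1,3,7-trien-1-yl]prop-2-enoic acid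
Product: 27 (1(10)Z,4E,6S,7S,8S,9R)-9-(TBS-oxy)-7,8-dihydroxygermacra-1(10),4,11(13)-trien-12,6-olide, via epoxy acid 26 (not isolated)
Conditions: VO(acac)2 (10 mol%), t-BuOOH (1.5 equiv, decane), CH2Cl2, 0 °C to rt
Reagents that add atoms: tert-butyl hydroperoxide, CC(C)(C)OO
Why: The C8 hydroxyl binds to the pentavalent vanadium alkylperoxide, and the peroxide oxygen is passed within the complex to the allylic C6=C7 bond on the face that carries O8; this gives the cis-epoxy alcohol 26, as is general for vanadium-catalysed epoxidation of cyclic allylic alcohols, medium rings included. The C12 acid, held on C7 through C11, then attacks C6 from the face opposite the oxirane oxygen, the oxirane being activated by the Lewis-acidic vanadium and by the acid itself; the closest known reaction type is hydroxyl-directed epoxidation of an allylic alcohol followed by lactonisation of a β,γ-epoxy acid to a β-hydroxy-γ-lactone. The lactone closes in the 5-endo mode with respect to the oxirane (the 4-exo mode would give a β-lactone), which is workable because C6 is allylic to C4=C5 and can bear positive charge in a loose SN2 transition state. C7 is set by the face of oxygen delivery, hence by the C8 carbinol (O7 cis to O8); C6 is set by inversion at the epoxide carbon, so O6 comes out trans to O7, and the C6–O and C7–C11 bonds are cis as the five-membered ring fusion requires. The step needs one alkene of four and one face: C6=C7 is the only alkene allylic to a free hydroxyl (C1=C10 is merely homoallylic to O8 and its own allylic O9 is silylated, C4=C5 is remote, C11=C13 is electron-poor), and the near-planar C5–C6–C7–C8 unit of the ring-cis alkene holds acid and epoxide in the geometry of the cis-fused product.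

Step 23
Reactants: 27 (1(10)Z,4E,6S,7S,8S,9R)-9-(TBS-oxy)-7,8-dihydroxygermacra-1(10),4,11(13)-trien-12,6-olide; 28 (2Z)-2-methylbut-2-enoic acid (angelic acid)
Product: 29 (1(10)Z,4E,6S,7R,8S,9R)-9-(TBS-oxy)-7-hydroxy-8-[(2Z)-2-methylbut-2-enoyloxy]germacra-1(10),4,11(13)-trien-12,6-olide
Conditions: 28, 2,4,6-Cl3C6H2COCl, Et3N, toluene, rt; then 27, 80 °C
Reagents that add atoms: none
Why: Yamaguchi-type mixed anhydride acylation; leaving out a nucleophilic catalyst avoids Z-to-E isomerisation of the angelate, and only the secondary O8 reacts because O7 is tertiary and O9 is silylated.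

Step 24
Reactants: 29 (1(10)Z,4E,6S,7R,8S,9R)-9-(TBS-oxy)-7-hydroxy-8-[(2Z)-2-methylbut-2-enoyloxy]germacra-1(10),4,11(13)-trien-12,6-olide
Product: 30 (1(10)Z,4E,6S,7R,8S,9R)-7,9-dihydroxy-8-[(2Z)-2-methylbut-2-enoyloxy]germacra-1(10),4,11(13)-trien-12,6-olide (CNP0292337.1)
Conditions: HF·pyridine, pyridine, THF, 0 °C to rt
Reagents that add atoms: none
Why: Buffered HF·pyridine cleaves the Si–O bond under mildly acidic conditions that should neither add to the methylene lactone nor isomerise the angelate nor move the acyl group from O8 to O9.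

## Compound list

1 | prop-2-yn-1-ol (propargyl alcohol) | C#CCO | starting material
2 | (2E)-3-iodo-2-methylprop-2-en-1-ol | OC/C(C)=C/I | intermediate
3 | (1E)-3-bromo-1-iodo-2-methylprop-1-ene | BrC/C(C)=C/I | intermediate
4 | {[(2E)-3-iodo-2-methylprop-2-en-1-yl]sulfonyl}benzene | O=S(=O)(C/C(C)=C/I)c1ccccc1 | intermediate
5 | diethyl (2S,3S)-2,3-dihydroxybutanedioate (diethyl D-tartrate) | CCOC(=O)[C@@H](O)[C@H](O)C(=O)OCC | starting material
6 | diethyl (2S,3S)-2-(TBS-oxy)-3-hydroxybutanedioate | CCOC(=O)[C@@H](O[Si](C)(C)C(C)(C)C)[C@H](O)C(=O)OCC | intermediate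
7 | ethyl (2S,3R)-2-(TBS-oxy)-3,4-dihydroxybutanoate | CCOC(=O)[C@@H](O[Si](C)(C)C(C)(C)C)[C@H](O)CO | intermediate
8 | ethyl (2S,3R)-2-(TBS-oxy)-3,4-bis(TES-oxy)butanoate | CCOC(=O)[C@@H](O[Si](C)(C)C(C)(C)C)[C@H](O[Si](CC)(CC)CC)CO[Si](CC)(CC)CC | intermediate
9 | (2S,3R)-2-(TBS-oxy)-3,4-bis(TES-oxy)butanal | O=C[C@@H](O[Si](C)(C)C(C)(C)C)[C@H](O[Si](CC)(CC)CC)CO[Si](CC)(CC)CC | intermediate
10 | (3R,4R)-1,1-dibromo-3-(TBS-oxy)-4,5-bis(TES-oxy)pent-1-ene | BrC(Br)=C[C@@H](O[Si](C)(C)C(C)(C)C)[C@H](O[Si](CC)(CC)CC)CO[Si](CC)(CC)CC | intermediate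
11 | lithium acetylide of (3R,4R)-3-(TBS-oxy)-4,5-bis(TES-oxy)pent-1-yne (not isolated) | [Li]C#C[C@@H](O[Si](C)(C)C(C)(C)C)[C@H](O[Si](CC)(CC)CC)CO[Si](CC)(CC)CC | intermediate
12 | methyl (4R,5R)-4-(TBS-oxy)-5,6-bis(TES-oxy)hex-2-ynoate | COC(=O)C#C[C@@H](O[Si](C)(C)C(C)(C)C)[C@H](O[Si](CC)(CC)CC)CO[Si](CC)(CC)CC | intermediate
13 | methyl (2Z,4R,5R)-4-(TBS-oxy)-3-methyl-5,6-bis(TES-oxy)hex-2-enoate | COC(=O)/C=C(/C)[C@@H](O[Si](C)(C)C(C)(C)C)[C@H](O[Si](CC)(CC)CC)CO[Si](CC)(CC)CC | intermediate
14 | methyl (2Z,4R,5S)-4-(TBS-oxy)-3-methyl-6-oxo-5-(TES-oxy)hex-2-enoate | COC(=O)/C=C(/C)[C@@H](O[Si](C)(C)C(C)(C)C)[C@H](O[Si](CC)(CC)CC)C=O | intermediate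
15 | methyl (2Z,4R,5R)-4-(TBS-oxy)-3-methyl-5-(TES-oxy)hept-2-en-6-ynoate | COC(=O)/C=C(/C)[C@@H](O[Si](C)(C)C(C)(C)C)[C@H](O[Si](CC)(CC)CC)C#C | intermediate
16 | methyl (2Z,4R,5R,8E)-10-(benzenesulfonyl)-4-(TBS-oxy)-3,9-dimethyl-5-(TES-oxy)deca-2,8-dien-6-ynoate | COC(=O)/C=C(/C)[C@@H](O[Si](C)(C)C(C)(C)C)[C@H](O[Si](CC)(CC)CC)C#C/C=C(\C)CS(=O)(=O)c1ccccc1 | intermediate
17 | (2Z,4R,5R,8E)-10-(benzenesulfonyl)-4-(TBS-oxy)-3,9-dimethyl-5-(TES-oxy)deca-2,8-dien-6-yn-1-ol | OC/C=C(/C)[C@@H](O[Si](C)(C)C(C)(C)C)[C@H](O[Si](CC)(CC)CC)C#C/C=C(\C)CS(=O)(=O)c1ccccc1 | intermediate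
18 | (2Z,4R,5S,6E,8E)-10-(benzenesulfonyl)-4-(TBS-oxy)-3,9-dimethyl-6-(tributylstannyl)-5-(TES-oxy)deca-2,6,8-trien-1-ol | OC/C=C(/C)[C@@H](O[Si](C)(C)C(C)(C)C)[C@H](O[Si](CC)(CC)CC)/C(=C\C=C(/C)CS(=O)(=O)c1ccccc1)[Sn](CCCC)(CCCC)CCCC | intermediate
19 | (2Z,4R,5S,6E,8E)-10-(benzenesulfonyl)-1-bromo-4-(TBS-oxy)-3,9-dimethyl-6-(tributylstannyl)-5-(TES-oxy)deca-2,6,8-triene | BrC/C=C(/C)[C@@H](O[Si](C)(C)C(C)(C)C)[C@H](O[Si](CC)(CC)CC)/C(=C\C=C(/C)CS(=O)(=O)c1ccccc1)[Sn](CCCC)(CCCC)CCCC | intermediate
20 | tributyl[(1E,3E,7Z,9R,10S)-5-(benzenesulfonyl)-9-(TBS-oxy)-4,8-dimethyl-10-(TES-oxy)cyclodeca-1,3,7-trien-1-yl]stannane (C3 epimers) | CCCC[Sn](CCCC)(CCCC)/C1=C/C=C(C)/C(S(=O)(=O)c2ccccc2)C/C=C(/C)[C@@H](O[Si](C)(C)C(C)(C)C)[C@@H]1O[Si](CC)(CC)CC | intermediate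
21 | tributyl[(1E,3E,7Z,9R,10S)-9-(TBS-oxy)-4,8-dimethyl-10-(TES-oxy)cyclodeca-1,3,7-trien-1-yl]stannane | CCCC[Sn](CCCC)(CCCC)/C1=C/C=C(C)/CC/C=C(/C)[C@@H](O[Si](C)(C)C(C)(C)C)[C@@H]1O[Si](CC)(CC)CC | intermediate
22 | methyl 2-bromoprop-2-enoate (methyl 2-bromoacrylate) | COC(=O)C(Br)=C | starting material
23 | methyl 2-[(1Z,3E,7Z,9R,10R)-9-(TBS-oxy)-4,8-dimethyl-10-(TES-oxy)cyclodeca-1,3,7-trien-1-yl]prop-2-enoate | C=C(C(=O)OC)/C1=C/C=C(C)/CC/C=C(/C)[C@@H](O[Si](C)(C)C(C)(C)C)[C@@H]1O[Si](CC)(CC)CC | intermediate
24 | methyl 2-[(1Z,3E,7Z,9R,10R)-9-(TBS-oxy)-10-hydroxy-4,8-dimethylcyclodeca-1,3,7-trien-1-yl]prop-2-enoate | C=C(C(=O)OC)/C1=C/C=C(C)/CC/C=C(/C)[C@@H](O[Si](C)(C)C(C)(C)C)[C@@H]1O | intermediate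
25 | 2-[(1Z,3E,7Z,9R,10R)-9-(TBS-oxy)-10-hydroxy-4,8-dimethylcyclodeca-1,3,7-trien-1-yl]prop-2-enoic acid | C=C(C(=O)O)/C1=C/C=C(C)/CC/C=C(/C)[C@@H](O[Si](C)(C)C(C)(C)C)[C@@H]1O | intermediate
26 | 6,7-epoxide of 25 on the face of the C8 hydroxyl, (6R,7S,8S,9R) in germacrane numbering (not isolated) | C=C(C(=O)O)[C@@]1(O2)[C@H]2/C=C(\C)CC/C=C(/C)[C@@H](O[Si](C)(C)C(C)(C)C)[C@@H]1O | intermediate
27 | (1(10)Z,4E,6S,7S,8S,9R)-9-(TBS-oxy)-7,8-dihydroxygermacra-1(10),4,11(13)-trien-12,6-olide | C=C1C(=O)O[C@H]2/C=C(\C)CC/C=C(/C)[C@@H](O[Si](C)(C)C(C)(C)C)[C@H](O)[C@@]12O | intermediate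
28 | (2Z)-2-methylbut-2-enoic acid (angelic acid) | C/C=C(/C)C(=O)O | starting material
29 | (1(10)Z,4E,6S,7R,8S,9R)-9-(TBS-oxy)-7-hydroxy-8-[(2Z)-2-methylbut-2-enoyloxy]germacra-1(10),4,11(13)-trien-12,6-olide | C=C1C(=O)O[C@H]2/C=C(\C)CC/C=C(/C)[C@@H](O[Si](C)(C)C(C)(C)C)[C@H](OC(=O)/C(C)=C\C)[C@@]12O | intermediate
30 | (1(10)Z,4E,6S,7R,8S,9R)-7,9-dihydroxy-8-[(2Z)-2-methylbut-2-enoyloxy]germacra-1(10),4,11(13)-trien-12,6-olide (CNP0292337.1) | C=C1C(=O)O[C@H]2/C=C(\C)CC/C=C(/C)[C@@H](O)[C@H](OC(=O)/C(C)=C\C)[C@@]12O | target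

## Step count and least certain steps

Total: 24 steps (3 for sulfone 4, 21 in the main line). Longest linear sequence: 21 steps, from 5 to 30 (steps 4–24).

**Step 22 (key step).**
- What may go wrong: the hydroxy acid may close onto O8 to the 8,12-lactone before it is epoxidised, which removes the directing hydroxyl and the nucleophile at once. Facial control may also be lost if the reacting ring conformer does not present C6=C7 to the vanadium-bound O8. The vinyl epoxide may be opened by an external nucleophile.
- Fallback: start from hydroxy ester 24, which has no free acid. VO(acac)2 and t-BuOOH should give the methyl ester of the 6,7-epoxide F1. Cleavage of the ester with Me3SnOH (1,2-dichloroethane, 60 °C) frees the carboxylate beside the epoxide, which closes to lactone 27, if necessary with a trace of camphorsulfonic acid. The route is rejoined at 27.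

**Step 15 (hydrostannation).**
- What may go wrong: tin may be delivered to C6 instead of C7. The bulk around C8 and the methyl group cis to the alkyne on C4 both favour the dienyl-side carbon and work against the polarising effect of the C8 oxygen.
- Fallback, regiochemistry fixed by construction: start from alkyne 15. Iodine (CH2Cl2, rt, dark) adds anti across the terminal alkyne to give the (E)-6,7-diiodoalkene F2. Sulfone 4 is converted with Bu3SnSnBu3 and Pd(PPh3)4 into the alkenylstannane F3. Stille coupling of F3 at the less hindered C6–I bond of F2 (Pd2(dba)3, AsPh3, CuI; no phosphine, to avoid deiodination) gives the 7-iodo diene ester F4, in which C5 sits trans to the remaining iodine. Palladium-catalysed stannylation with Bu3SnSnBu3 gives the 7-stannyl ester F5, and i-Bu2AlH reduction returns to 18.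

**Step 17 (ring closure).**
- What may go wrong: intermolecular alkylation (oligomers), elimination of HBr from the allylic bromide, or alkylation through the far end of the dienyl sulfone anion. A ten-membered closure is slow and both termini are ambident.
- Fallback: start from alcohol 18. Methyl chloroformate and pyridine give the allylic methyl carbonate F6. The sulfone is deprotonated with LiN(SiMe3)2 and the ring is closed with Pd(PPh3)4 and dppe at high dilution, by attack of the sulfonyl carbanion on the π-allyl palladium complex (Tsuji–Trost alkylation). This closure does not depend on an SN2 trajectory at C2 and rejoins the route at 20.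

**Step 19 (Stille coupling on the ring).**
- What may go wrong: transmetalation at the hindered ring stannane may be slow, leading to protodestannylation of 21 and polymerisation of the bromoacrylate.
- Fallback with reversed polarity: start from 21. Iodine (CH2Cl2, 0 °C) replaces tin with retention to give the ring alkenyl iodide F7. Coupling of F7 with methyl 2-(tributylstannyl)prop-2-enoate F8 (Pd(PPh3)4, CuI, DMF) puts the unhindered stannane on the acrylate partner and returns to 23.

## Further compounds

F1 | step 22 | methyl ester of the 6,7-epoxide (epoxide of 24 on the face of the C8 hydroxyl) | C=C(C(=O)OC)[C@@]1(O2)[C@H]2/C=C(\C)CC/C=C(/C)[C@@H](O[Si](C)(C)C(C)(C)C)[C@@H]1O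
F2 | step 15 | methyl (2Z,6E)-4-(TBS-oxy)-6,7-diiodo-3-methyl-5-(TES-oxy)hepta-2,6-dienoate, C4/C5 configured as in 15 | COC(=O)/C=C(/C)[C@@H](O[Si](C)(C)C(C)(C)C)[C@H](O[Si](CC)(CC)CC)/C(I)=C\I
F3 | step 15 | tributyl[(1E)-3-(benzenesulfonyl)-2-methylprop-1-en-1-yl]stannane | CCCC[Sn](CCCC)(CCCC)/C=C(\C)CS(=O)(=O)c1ccccc1
F4 | step 15 | methyl 10-(benzenesulfonyl)-4-(TBS-oxy)-6-iodo-3,9-dimethyl-5-(TES-oxy)deca-2,6,8-trienoate (2Z, 8E, C8 of the chain cis to C5 of the chain) | COC(=O)/C=C(/C)[C@@H](O[Si](C)(C)C(C)(C)C)[C@H](O[Si](CC)(CC)CC)/C(I)=C\C=C(/C)CS(=O)(=O)c1ccccc1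
F5 | step 15 | methyl ester corresponding to alcohol 18 (6-tributylstannyl trienoate) | COC(=O)/C=C(/C)[C@@H](O[Si](C)(C)C(C)(C)C)[C@H](O[Si](CC)(CC)CC)/C(=C\C=C(/C)CS(=O)(=O)c1ccccc1)[Sn](CCCC)(CCCC)CCCC
F6 | step 17 | methyl carbonate of alcohol 18 | COC(=O)OC/C=C(/C)[C@@H](O[Si](C)(C)C(C)(C)C)[C@H](O[Si](CC)(CC)CC)/C(=C\C=C(/C)CS(=O)(=O)c1ccccc1)[Sn](CCCC)(CCCC)CCCC
F7 | step 19 | ring alkenyl iodide corresponding to stannane 21 (iodine on C7) | I/C1=C/C=C(C)/CC/C=C(/C)[C@@H](O[Si](C)(C)C(C)(C)C)[C@@H]1O[Si](CC)(CC)CC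
F8 | step 19 | methyl 2-(tributylstannyl)prop-2-enoate | COC(=O)C(=C)[Sn](CCCC)(CCCC)CCCC
A1 | alternative 1 | protected (1(10)Z,4E)-cyclodecadiene: 6-OTES, 7,8-O-isopropylidene, 9-OTBS, 7-(trimethylsilylethynyl) | CC[Si](CC)(CC)O[C@H]2/C=C(\C)CC/C=C(/C)[C@@H](O[Si](C)(C)C(C)(C)C)[C@H](OC(C)(C)O4)[C@@]24C#C[Si](C)(C)C
A2 | alternative 2 | ten-membered C6 allylic alcohol: 7,8-O-isopropylidene, 9-OTBS, 7-[3-(TBS-oxy)prop-1-en-2-yl] | O[C@H]2/C=C(\C)CC/C=C(/C)[C@@H](O[Si](C)(C)C(C)(C)C)[C@H](OC(C)(C)O4)[C@@]24C(=C)CO[Si](C)(C)C(C)(C)C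
A3 | alternative 3 | protected (1(10)Z,4E)-cyclodecadiene: 6-OTES, 7,8-O-isopropylidene, 9-OTBS, 7-ethynyl | CC[Si](CC)(CC)O[C@H]2/C=C(\C)CC/C=C(/C)[C@@H](O[Si](C)(C)C(C)(C)C)[C@H](OC(C)(C)O4)[C@@]24C#C
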